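Ring numbering: C1 (side chain), C2, C3 (OH), C4, C5 (OMe), C6 (OAc); side chain C1′, C2′.
Cuts: C4=C5 (enol ether–olefin ring-closing metathesis of triene 21); the two =CH2 caps (Tebbe methylenation of a C5 methyl ester, sulfonium-ylide homologation at C4); C1–C1′ (vinyllithium plus epoxide 4).
Map: C5–C6–C1–C2–C3–C4 are C1–C6 of levoglucosenone 5. Its C1–O–C6 anhydro bridge is exchanged for the C5=C4 double bond.
Forward: iodinate and reduce 5, couple with 4, unzip both acetal C–O bonds as a dithiane, cap C4 and then C5, swap silyl for acetyl, close the carbocycle, desilylate.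
Stereochemistry: C3 is C5 of the D-sugar, C6 comes from hydride attack anti to the anhydro bridge, and C2′ comes from (R)-epichlorohydrin. No stereocentre is made after step 3.
Enabling feature: the C1=C2 olefin is born inside the pyranose ring, so it is Z. It holds C3 and C6, and with them C4 and C5, on one side, giving a 1,4,7-triene pre-folded for six-ring closure.

Key step: step 14

Assumption: 1, 2 and 5 are taken as commercial, and hydride addition to 6 is taken to follow the facial preference known for the parent enone 5.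

Step 1
Reactants: 1 (R)-epichlorohydrin; 2 decylmagnesium bromide
Product: 4 (2R)-2-undecyloxirane, via chlorohydrin 3 (not isolated)
Conditions: CuI (cat.), THF, −40 to 0 °C; then aq NaOH, rt
Reagents that add atoms: none
Why: Copper-catalysed Grignard opening of the epoxide at its CH2 terminus followed by Williamson closure onto CH2Cl never touches the stereocentre, so the R configuration of 1 is carried into 4.

Step 2
Reactants: 5 levoglucosenone
Product: 6 3-iodolevoglucosenone
Conditions: I2, pyridine, CH2Cl2, 0 °C to rt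
Reagents that add atoms: iodine II
Why: Pyridine-mediated α-iodination of the enone (Baylis–Hillman-type addition, iodination of the enolate, elimination) puts the halogen only on sugar C3, the future ring C1.

Step 3
Reactants: 6 3-iodolevoglucosenone
Product: 7 1,6-anhydro-3,4-dideoxy-3-iodo-β-D-threo-hex-3-enopyranose
Conditions: NaBH4, CeCl3·7H2O, MeOH, −78 to 0 °C
Reagents that add atoms: none
Why: In this Luche 1,2-reduction the 1,6-anhydro bridge shields one face of the bicyclic ketone, so hydride should arrive from the other face and give the D-threo alcohol, which sets ring C6 as S.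

Step 4
Reactants: 7 1,6-anhydro-3,4-dideoxy-3-iodo-β-D-threo-hex-3-enopyranose; 4 (2R)-2-undecyloxirane
Product: 9 1,6-anhydro-3,4-dideoxy-3-C-[(2R)-2-hydroxytridecyl]-β-D-threo-hex-3-enopyranose, via dilithio species 8 (not isolated)
Conditions: MeLi (1 equiv), Et2O, −78 °C; t-BuLi (2 equiv), −78 °C; 4, BF3·OEt2, −78 °C; aq NaHCO3
Reagents that add atoms: methyllithium [Li]C; tert-butyllithium [Li]C(C)(C)C (lithium kept only in 8)
Why: Lithium–iodine exchange on the lithium alkoxide gives a ring vinyllithium that cannot eliminate (a cyclic allene would result) and opens the BF3-activated terminal epoxide at CH2 in an SN2 sense, so C1–C1′ forms with C2′ untouched.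

Step 5
Reactants: 9 1,6-anhydro-3,4-dideoxy-3-C-[(2R)-2-hydroxytridecyl]-β-D-threo-hex-3-enopyranose
Product: 10 (3Z)-3,4-dideoxy-3-C-[(2R)-2-hydroxytridecyl]-D-threo-hex-3-enose propane-1,3-diyl dithioacetal
Conditions: HS(CH2)3SH, BF3·OEt2, CH2Cl2, −40 to −10 °C
Reagents that add atoms: propane-1,3-dithiol SCCCS
Why: Lewis-acid transthioacetalisation exchanges both acetal C–O bonds of the anomeric carbon for the chelating dithiol, which unzips the two rings, frees O5 and O6 and leaves the former ring olefin as a Z trisubstituted alkene.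

Step 6
Reactants: 10 (3Z)-3,4-dideoxy-3-C-[(2R)-2-hydroxytridecyl]-D-threo-hex-3-enose propane-1,3-diyl dithioacetal
Product: 12 (3Z)-5,6-anhydro-3,4-dideoxy-3-C-[(2R)-2-hydroxytridecyl]-D-threo-hex-3-enose propane-1,3-diyl dithioacetal, via 6-O-tosylate 11 (not isolated)
Conditions: TsCl, Et3N, Bu2SnO (cat.), CH2Cl2, 0 °C; then K2CO3, MeOH, 0 °C
Reagents that add atoms: p-toluenesulfonyl chloride Cc1ccc(cc1)S(Cl)(=O)=O (atoms kept only in 11)
Why: Stannylene-catalysed sulfonylation picks the primary hydroxyl of the only 1,2-diol and mild base closes the terminal epoxide (intramolecular Williamson reaction) with retention at the carbinol carbon, so O5 is masked and only the two hydroxyls that end as acetates stay free.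

Step 7
Reactants: 12 (3Z)-5,6-anhydro-3,4-dideoxy-3-C-[(2R)-2-hydroxytridecyl]-D-threo-hex-3-enose propane-1,3-diyl dithioacetal
Product: 13 2,2′-bis-O-triethylsilyl ether of 12
Conditions: TESCl, imidazole, DMAP (cat.), DMF, 0 °C to rt
Reagents that add atoms: chlorotriethylsilane CC[Si](Cl)(CC)CC
Why: Standard silyl ether formation on the two remaining secondary alcohols runs under weakly basic conditions that leave the vinyl epoxide and the dithiane alone.

Step 8
Reactants: 13 2,2′-bis-O-triethylsilyl ether of 12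
Product: 14 (3Z)-3,4,6,7-tetradeoxy-2-O-triethylsilyl-3-C-[(2R)-2-(triethylsilyloxy)tridecyl]-D-threo-hepta-3,6-dienose propane-1,3-diyl dithioacetal
Conditions: Me3SI, n-BuLi, THF, −10 °C to rt
Reagents that add atoms: trimethylsulfonium iodide C[S+](C)C.[I-]
Why: In this one-carbon homologation of a terminal epoxide to an allylic alcohol, dimethylsulfonium methylide opens the epoxide at CH2 and the sulfonium alkoxide loses dimethyl sulfide by ylide-mediated elimination, which delivers the C4 vinyl group and frees the C3 oxygen without touching that stereocentre.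

Step 9
Reactants: 14 (3Z)-3,4,6,7-tetradeoxy-2-O-triethylsilyl-3-C-[(2R)-2-(triethylsilyloxy)tridecyl]-D-threo-hepta-3,6-dienose propane-1,3-diyl dithioacetal
Product: 15 5-O-tert-butyldimethylsilyl ether of 14
Conditions: TBSCl, imidazole, DMF, rt
Reagents that add atoms: tert-butylchlorodimethylsilane CC(C)(C)[Si](C)(C)Cl
Why: Silylation of the only free hydroxyl with a group that leaves much more slowly under fluoride than triethylsilyl fixes the later differentiation of the C3 oxygen from those on C6 and C2′.

Step 10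
Reactants: 15 5-O-tert-butyldimethylsilyl ether of 14
Product: 16 aldehydo form of 15 (dithiane replaced by CHO)
Conditions: MeI, CaCO3, MeCN/H2O, 40 °C
Reagents that add atoms: water O
Why: Alkylative dithiane hydrolysis (S-methylation, then water) runs at neutral pH over calcium carbonate, so the silyl ethers and the epimerisable α-silyloxy β,γ-unsaturated aldehyde should survive.

Step 11
Reactants: 16 aldehydo form of 15 (dithiane replaced by CHO)
Product: 18 methyl (3Z)-5-O-tert-butyldimethylsilyl-3,4,6,7-tetradeoxy-2-O-triethylsilyl-3-C-[(2R)-2-(triethylsilyloxy)tridecyl]-D-threo-hepta-3,6-dienonate, via carboxylic acid 17 (not isolated)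
Conditions: NaClO2, NaH2PO4, 2-methyl-2-butene, t-BuOH/H2O, 0 °C; extraction; TMSCHN2, PhMe/MeOH, 0 °C
Reagents that add atoms: sodium chlorite [Na+].[O-]Cl=O; (trimethylsilyl)diazomethane C[Si](C)(C)C=[N+]=[N-]
Why: Pinnick oxidation with an alkene scavenger followed by diazoalkane esterification raises the former anomeric carbon to the ester level without base, so C6 is not epimerised and the olefin does not move into conjugation.

Step 12
Reactants: 18 methyl ester
Product: 19 (3S,4Z,6R)-6-(tert-butyldimethylsilyloxy)-2-methoxy-3-(triethylsilyloxy)-4-[(2R)-2-(triethylsilyloxy)tridecyl]octa-1,4,7-triene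
Conditions: Tebbe reagent, pyridine (cat.), THF/PhMe, −40 to 0 °C; aq NaOH quench
Reagents that add atoms: Tebbe reagent [CH3-].[CH3-].[CH2-2].[Cl-].[Al+3].[Ti+4].c1cc[cH-]c1.c1cc[cH-]c1
Why: Tebbe methylenation converts the only carbonyl group into the 1-methoxyvinyl group under non-basic conditions and is placed before any acetate is present.

Step 13
Reactants: 19 tris-silylated triene
Product: 21 (3S,4Z,6R)-3-acetoxy-4-[(2R)-2-acetoxytridecyl]-6-(tert-butyldimethylsilyloxy)-2-methoxyocta-1,4,7-triene, via diol 20 (not isolated)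
Conditions: TBAF (2 equiv), THF, −20 °C; then Ac2O, Et3N, DMAP (cat.), 0 °C
Reagents that add atoms: acetic anhydride CC(=O)OC(C)=O
Why: In this chemoselective desilylation–acylation, fluoride cleaves the two triethylsilyl ethers far faster than the tert-butyldimethylsilyl ether, no acid touches the enol ether, and both oxygens are acetylated in the same flask.

Step 14
Reactants: 21 (3S,4Z,6R)-3-acetoxy-4-[(2R)-2-acetoxytridecyl]-6-(tert-butyldimethylsilyloxy)-2-methoxyocta-1,4,7-triene
Product: 22 (1S,4S)-6-[(2R)-2-acetoxytridecyl]-4-(tert-butyldimethylsilyloxy)-2-methoxycyclohexa-2,5-dien-1-yl acetate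
Conditions: Hoveyda–Grubbs II (cat.), 2,6-dichloro-1,4-benzoquinone (cat.), CH2Cl2 (high dilution), 40 °C, Ar purge
Reagents that add atoms: none
Why: This is a ring-closing enol ether–olefin metathesis in which the ruthenium alkylidene loads on the only monosubstituted olefin (the C4 vinyl), adds across the 1-methoxyvinyl group through a ruthenacyclobutane and cycloreverts to the C4=C5 bond and Ru=CH2, with ethene as the only by-product. The closest known reaction types are the ruthenium-catalysed closure of acyclic enol ethers to cyclic enol ethers and the closure of 1,4,7-trienes to cyclohexa-1,4-dienes. The single ring formed is the six-membered carbocycle, closed by joining the termini of the C4–C3–C2=C1–C6–C5 chain, whose Z C1=C2 bond (a relic of the pyranose ring) already holds them side by side. No stereocentre is created and C3, C6 and C2′ are spectators, so the trans-1,4 relationship in the ring is simply that of the D-threo chain. The step needs site selectivity (initiation at the vinyl group and not at the enol ether, which would give an inert methoxycarbene, and no reaction at the trisubstituted C1=C2 olefin), and the substitution pattern secures this because intramolecular attack on the 1,1-disubstituted enol ether can only hand its CH2 to ruthenium. It also needs neutral, mild conditions because the product can lose acetic acid or silanol to give an arene, hence the late closure, 40 °C, high dilution and a quinone to quench ruthenium hydrides.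

Step 15
Reactants: 22 (1S,4S)-6-[(2R)-2-acetoxytridecyl]-4-(tert-butyldimethylsilyloxy)-2-methoxycyclohexa-2,5-dien-1-yl acetate
Product: 23 (1S,4S)-6-[(2R)-2-acetoxytridecyl]-4-hydroxy-2-methoxycyclohexa-2,5-dien-1-yl acetate (CNP0081579.1)
Conditions: TBAF/AcOH (1:1), THF, 0 °C
Reagents that add atoms: none
Why: Buffered fluoride desilylation works at near-neutral pH, so the enol ether, the two acetates (which cannot migrate to the trans-disposed C3 oxygen) and the aromatisation-prone diene should be preserved.

Compound list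
1 | (R)-epichlorohydrin | ClC[C@H]1CO1 | starting material
2 | decylmagnesium bromide | CCCCCCCCCC[Mg]Br | starting material
3 | (2R)-1-chlorotridecan-2-ol | CCCCCCCCCCC[C@@H](O)CCl | intermediate
4 | (2R)-2-undecyloxirane | CCCCCCCCCCC[C@@H]1CO1 | intermediate
5 | levoglucosenone (1,6-anhydro-3,4-dideoxy-β-D-glycero-hex-3-enopyranos-2-ulose) | C1[C@@H]2C=CC(=O)[C@H](O1)O2 | starting material
6 | 3-iodolevoglucosenone | C1[C@@H]2C=C(I)C(=O)[C@H](O1)O2 | intermediate
7 | 1,6-anhydro-3,4-dideoxy-3-iodo-β-D-threo-hex-3-enopyranose | C1[C@@H]2C=C(I)[C@H](O)[C@H](O1)O2 | intermediate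
8 | 3-lithio lithium 2-alkoxide derived from 7 | C1[C@@H]2C=C([Li])[C@H](O[Li])[C@H](O1)O2 | intermediate
9 | 1,6-anhydro-3,4-dideoxy-3-C-[(2R)-2-hydroxytridecyl]-β-D-threo-hex-3-enopyranose | C1[C@@H]2C=C(C[C@H](O)CCCCCCCCCCC)[C@H](O)[C@H](O1)O2 | intermediate
10 | (3Z)-3,4-dideoxy-3-C-[(2R)-2-hydroxytridecyl]-D-threo-hex-3-enose propane-1,3-diyl dithioacetal | OC[C@@H](O)/C=C(/C[C@H](O)CCCCCCCCCCC)\[C@H](O)C1SCCCS1 | intermediate
11 | 6-O-tosylate of 10 | Cc1ccc(cc1)S(=O)(=O)OC[C@@H](O)/C=C(/C[C@H](O)CCCCCCCCCCC)\[C@H](O)C1SCCCS1 | intermediate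
12 | (3Z)-5,6-anhydro-3,4-dideoxy-3-C-[(2R)-2-hydroxytridecyl]-D-threo-hex-3-enose propane-1,3-diyl dithioacetal | C1O[C@H]1/C=C(/C[C@H](O)CCCCCCCCCCC)\[C@H](O)C1SCCCS1 | intermediate
13 | 2,2′-bis-O-triethylsilyl ether of 12 | C1O[C@H]1/C=C(/C[C@H](O[Si](CC)(CC)CC)CCCCCCCCCCC)\[C@H](O[Si](CC)(CC)CC)C1SCCCS1 | intermediate
14 | (3Z)-3,4,6,7-tetradeoxy-2-O-triethylsilyl-3-C-[(2R)-2-(triethylsilyloxy)tridecyl]-D-threo-hepta-3,6-dienose propane-1,3-diyl dithioacetal | C=C[C@@H](O)/C=C(/C[C@H](O[Si](CC)(CC)CC)CCCCCCCCCCC)\[C@H](O[Si](CC)(CC)CC)C1SCCCS1 | intermediate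
15 | 5-O-tert-butyldimethylsilyl ether of 14 | C=C[C@@H](O[Si](C)(C)C(C)(C)C)/C=C(/C[C@H](O[Si](CC)(CC)CC)CCCCCCCCCCC)\[C@H](O[Si](CC)(CC)CC)C1SCCCS1 | intermediate
16 | aldehydo form of 15 (dithiane replaced by CHO) | C=C[C@@H](O[Si](C)(C)C(C)(C)C)/C=C(/C[C@H](O[Si](CC)(CC)CC)CCCCCCCCCCC)\[C@H](O[Si](CC)(CC)CC)C=O | intermediate
17 | carboxylic acid from 16 | C=C[C@@H](O[Si](C)(C)C(C)(C)C)/C=C(/C[C@H](O[Si](CC)(CC)CC)CCCCCCCCCCC)\[C@H](O[Si](CC)(CC)CC)C(=O)O | intermediate
18 | methyl ester of 17 | C=C[C@@H](O[Si](C)(C)C(C)(C)C)/C=C(/C[C@H](O[Si](CC)(CC)CC)CCCCCCCCCCC)\[C@H](O[Si](CC)(CC)CC)C(=O)OC | intermediate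
19 | (3S,4Z,6R)-6-(tert-butyldimethylsilyloxy)-2-methoxy-3-(triethylsilyloxy)-4-[(2R)-2-(triethylsilyloxy)tridecyl]octa-1,4,7-triene | C=C[C@@H](O[Si](C)(C)C(C)(C)C)/C=C(/C[C@H](O[Si](CC)(CC)CC)CCCCCCCCCCC)\[C@H](O[Si](CC)(CC)CC)C(=C)OC | intermediate
20 | (3S,4Z,6R)-6-(tert-butyldimethylsilyloxy)-4-[(2R)-2-hydroxytridecyl]-2-methoxyocta-1,4,7-trien-3-ol | C=C[C@@H](O[Si](C)(C)C(C)(C)C)/C=C(/C[C@H](O)CCCCCCCCCCC)\[C@H](O)C(=C)OC | intermediate
21 | (3S,4Z,6R)-3-acetoxy-4-[(2R)-2-acetoxytridecyl]-6-(tert-butyldimethylsilyloxy)-2-methoxyocta-1,4,7-triene | C=C[C@@H](O[Si](C)(C)C(C)(C)C)/C=C(/C[C@H](OC(C)=O)CCCCCCCCCCC)\[C@H](OC(C)=O)C(=C)OC | intermediate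
22 | (1S,4S)-6-[(2R)-2-acetoxytridecyl]-4-(tert-butyldimethylsilyloxy)-2-methoxycyclohexa-2,5-dien-1-yl acetate | CCCCCCCCCCC[C@H](CC1=C[C@H](O[Si](C)(C)C(C)(C)C)C=C(OC)[C@H]1OC(C)=O)OC(C)=O | intermediate
23 | (1S,4S)-6-[(2R)-2-acetoxytridecyl]-4-hydroxy-2-methoxycyclohexa-2,5-dien-1-yl acetate | CCCCCCCCCCC[C@H](CC1=C[C@H](O)C=C(OC)[C@H]1OC(C)=O)OC(C)=O | target

Total step count: 15. Longest linear sequence: 14 (steps 2–15, from levoglucosenone).

Steps most likely to fail

1. Step 14.
What may go wrong: the catalyst may be drained by loading on the enol ether to give an unreactive methoxy-substituted ruthenium carbene. Ruthenium hydrides may also shift the double bonds and trigger loss of acetic acid with aromatisation.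
Fallback: this sets out from ester 18 and replaces steps 12–14 by an ester–alkene cyclisation. A reduced-titanium ethylidene reagent of the Takai–Utimoto type (TiCl4, Zn, PbCl2 cat., TMEDA, CH3CHBr2, THF, 65 °C) exchanges with the vinyl group. The titanium alkylidene so formed olefinates the methyl ester intramolecularly to give the ring-closed tris-silyl ether F1. TBAF (2 equiv, −20 °C) then gives the ring diol F2, and Ac2O/Et3N/DMAP brings the material back to the route at 22.

2. Step 5.
What may go wrong: under the Lewis acid the liberated (Z)-ene-1,4-diol may cyclodehydrate to a dihydrofuran, or an allylic C–O bond may ionise and be captured by thiol.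
Fallback: this sets out from 9 and breaks the bridge first, with all nucleophilic hydroxyls masked. Acetolysis (Ac2O, TESOTf cat., 0 °C) gives the pyranose tetraacetate F3. Its more reactive anomeric acetate is exchanged with propane-1,3-dithiol (BF3·OEt2, −40 °C) to give the acyclic triacetate dithiane F4. Methanolysis (K2CO3, MeOH) rejoins the route at 10.

3. Step 8.
What may go wrong: the ylide may attack at the allylic epoxide carbon or in an SN2′ sense, or the sequence may stall at the sulfonium alkoxide stage.
Fallback: this sets out from 13 and separates addition from elimination by selenium chemistry. (Phenylselanyl)methyllithium, made from bis(phenylselanyl)methane and n-BuLi at −78 °C, opens the epoxide at CH2 to give the γ-hydroxy selenide F5. One equivalent of mCPBA at −78 °C oxidises selenium in preference to sulfur to give the selenoxide F6. On warming with i-Pr2NH, F6 undergoes syn elimination and returns to the route at 14.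

Further compounds
F1 | step 14 | ring-closed tris-silyl ether (22 with OSiEt3 in place of both OAc) | CCCCCCCCCCC[C@H](CC1=C[C@H](O[Si](C)(C)C(C)(C)C)C=C(OC)[C@H]1O[Si](CC)(CC)CC)O[Si](CC)(CC)CC
F2 | step 14 | ring diol (22 with OH in place of both OAc) | CCCCCCCCCCC[C@H](CC1=C[C@H](O[Si](C)(C)C(C)(C)C)C=C(OC)[C@H]1O)O
F3 | step 5 | 1,2,6-tri-O-acetyl-3-C-[(2R)-2-acetoxytridecyl]-3,4-dideoxy-D-threo-hex-3-enopyranose (anomeric mixture) | CC(=O)OC[C@@H]1C=C(C[C@H](OC(C)=O)CCCCCCCCCCC)[C@H](OC(C)=O)C(OC(C)=O)O1
F4 | step 5 | 2,6,2′-tri-O-acetyl derivative of 10 | CC(=O)OC[C@@H](O)/C=C(/C[C@H](OC(C)=O)CCCCCCCCCCC)\[C@H](OC(C)=O)C1SCCCS1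
F5 | step 8 | γ-hydroxy selenide (13 opened at CH2 by PhSeCH2) | c1ccccc1[Se]CC[C@@H](O)/C=C(/C[C@H](O[Si](CC)(CC)CC)CCCCCCCCCCC)\[C@H](O[Si](CC)(CC)CC)C1SCCCS1
F6 | step 8 | selenoxide of F5 | O=[Se](c1ccccc1)CC[C@@H](O)/C=C(/C[C@H](O[Si](CC)(CC)CC)CCCCCCCCCCC)\[C@H](O[Si](CC)(CC)CC)C1SCCCS1
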